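Numbering: o
xane ring O1–C2–C3–C4–C5–C6. C2 carries C1'H2–C2'H2–guaiacyl, C4 the hydroxyl and C6 the syringyl group. The target is (2S,4R,6S), with all three ring substituents cis and equatorial.
Enabling feature: O1 sits on C2, so C2 is a latent oxocarbenium carbon and C1' is the β-carbon of a vinyl ether O1–C2=C1'. C2' is a former aldehyde carbon, and C3–C4 (oxygen at C4) is a latent 2-substituted allylsilane tied to O1 through C5–C6.
Cuts: first C4–OH back to C4=O and C4=CH2, and C2'H2 back to C2'H(OH). Then C1'–C2' and C2–C3 are cut together, then O1–C2 (vinyl transfer), then C5–C6 (allylation of the syringyl aldehyde).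
Forward: C5–C6 is made first and O1 is vinylated. One flask then joins the vanillin half and closes the oxane, the only ring that has to be built, and the C4 and C2' oxidation levels are adjusted last.
Stereochemistry: C6 comes from an (S)-BINOL/Ti(OiPr)4 allylation, C2 from C6 through a chair ring closure (2,6-cis), and C4 from axial hydride delivery to the oxan-4-one. The C2' carbinol is uncontrolled and is erased.

Key step: step 6

Assumption: the facial sense of the (S)-BINOL/Ti(OiPr)4 catalyst known for aromatic aldehydes (Si-face attack, (S)-carbinol) is taken to hold for pivaloylated syringaldehyde. If it does not, (R)-BINOL is used.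

Step 1
Reactants: 1 syringaldehyde (4-hydroxy-3,5-dimethoxybenzaldehyde)
Product: 2 4-formyl-2,6-dimethoxyphenyl pivalate
Conditions: PivCl, Et3N, DMAP (cat.), CH2Cl2, 0 → 23 °C
Reagents that add atoms: pivaloyl chloride, CC(C)(C)C(=O)Cl
Why: DMAP-catalysed O-acylation of the phenol should be clean, and the bulky electron-withdrawing ester tolerates Lewis acid, ozone and hydrogenation while lowering the donor strength of the ring towards the future benzylic C6 position.

Step 2
Reactants: 3 vanillin (4-hydroxy-3-methoxybenzaldehyde)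
Product: 4 4-formyl-2-methoxyphenyl pivalate
Conditions: PivCl, Et3N, DMAP (cat.), CH2Cl2, 0 → 23 °C
Reagents that add atoms: pivaloyl chloride, CC(C)(C)C(=O)Cl
Why: The same nucleophile-catalysed O-acylation turns vanillin into a more electrophilic aldehyde whose later C2' carbinol is slow to ionise.

Step 3
Reactants: 5 2-(chloromethyl)allyltrimethylsilane
Product: 6 tributyl[2-(trimethylsilylmethyl)allyl]stannane
Conditions: Bu3SnH, LiN(iPr)2, THF, 0 °C; then 5, −78 → 0 °C
Reagents that add atoms: tributyltin hydride, CCCC[SnH](CCCC)CCCC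
Why: Bu3SnLi, formed by deprotonation of Bu3SnH, displaces the allylic chloride (SN2 stannylation), and direct and allylic-shift attack lead to the same constitution, so no regiochemical issue arises.

Step 4
Reactants: 2 4-formyl-2,6-dimethoxyphenyl pivalate; 6 tributyl[2-(trimethylsilylmethyl)allyl]stannane
Product: 7 4-[(1S)-1-hydroxy-3-(trimethylsilylmethyl)but-3-en-1-yl]-2,6-dimethoxyphenyl pivalate
Conditions: (S)-BINOL (20 mol %), Ti(OiPr)4 (10 mol %), 4 Å molecular sieves, CH2Cl2, −20 °C; aq NaHCO3
Reagents that add atoms: none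
Why: Keck asymmetric allylation: the allylstannane terminus is far more nucleophilic than the allylsilane, so SE2' addition with loss of tin forms C5–C6 and leaves the allylsilane, while the (S)-BINOL titanium complex directs attack to the Si face of the aldehyde and sets the (S) centre that becomes C6.

Step 5
Reactants: 7 4-[(1S)-1-hydroxy-3-(trimethylsilylmethyl)but-3-en-1-yl]-2,6-dimethoxyphenyl pivalate; 8 ethyl vinyl ether
Product: 9 4-[(1S)-1-(ethenyloxy)-3-(trimethylsilylmethyl)but-3-en-1-yl]-2,6-dimethoxyphenyl pivalate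
Conditions: 8 (solvent), Hg(OCOCF3)2 (20 mol %), Et3N (cat.), 23 °C; chromatography on Et3N-washed silica
Reagents that add atoms: none
Why: Transetherification (vinyl exchange) catalysed by divalent mercury proceeds by reversible alkoxymercuration and loss of ethanol, is driven by the large excess of 8, leaves the C6–O bond and its configuration untouched, and the amine buffer protects the allylsilane and the product from acid.

Step 6
Reactants: 9 4-[(1S)-1-(ethenyloxy)-3-(trimethylsilylmethyl)but-3-en-1-yl]-2,6-dimethoxyphenyl pivalate; 4 4-formyl-2-methoxyphenyl pivalate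
Product: 11 (2R,6S)-6-(3,5-dimethoxy-4-pivaloyloxyphenyl)-2-[2-hydroxy-2-(3-methoxy-4-pivaloyloxyphenyl)ethyl]-4-methyleneoxane (2,6-cis; both C2' epimers), via boron aldolate oxocarbenium ion 10 (not isolated)
Conditions: 4 (1.5 equiv), BF3·OEt2 (2.5 equiv), 2,6-di-tert-butylpyridine (1.5 equiv), CH2Cl2, −78 °C; aq NaHCO3
Reagents that add atoms: none
Why: The BF3-bound aldehyde 4 is attacked by the vinyl ether β-carbon C1' (Mukaiyama-type aldol addition of an alkyl enol ether), which forms C1'–C2' and leaves the (E)-oxocarbenium ion 10 at C2=O1. The tethered 2-substituted allylsilane then adds through its terminal CH2 (future C3) to C2 in a silyl-terminated Prins closure, 6-endo-trig with respect to both the C=O+ and the C=C unit, and loss of Me3SiF from the β-silyl cation at C4 fixes the exocyclic methylene; the sequence as a whole is the known Mukaiyama aldol–Prins cascade of homoallylic vinyl ethers that carry an allylsilane. C2 is set by C6: in the chair transition state the C6 aryl group and the C2 side chain of the (E)-ion both lie equatorial, which gives the 2,6-cis ring, (2R,6S) by CIP ranking at this stage. C2' has no controlling element, so both epimers are expected, and both are carried on because this carbon becomes CH2 in steps 8 and 9. The step needs the enol ether to reach 4 before the allylsilane does, and needs ring closure to outrun a second aldol addition, 2-oxonia-Cope scrambling and benzylic ionisation; the oxygen-activated alkene secures the first, intramolecular capture with irreversible desilylation secures the next two, and the para pivaloyloxy and purely meta methoxy groups, which make both benzylic cations poor, secure the last. The hindered pyridine removes adventitious protic acid that would hydrolyse the vinyl ether or protodesilylate the allylsilane.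

Step 7
Reactants: 11 (2R,6S)-6-(3,5-dimethoxy-4-pivaloyloxyphenyl)-2-[2-hydroxy-2-(3-methoxy-4-pivaloyloxyphenyl)ethyl]-4-methyleneoxane
Product: 12 (2S,6S)-6-(3,5-dimethoxy-4-pivaloyloxyphenyl)-2-[2-hydroxy-2-(3-methoxy-4-pivaloyloxyphenyl)ethyl]oxan-4-one (both C2' epimers; the C2 descriptor changes by CIP ranking only)
Conditions: O3, Sudan Red 7B (indicator), CH2Cl2–MeOH, −78 °C; then Me2S, −78 → 23 °C
Reagents that add atoms: ozone, [O-][O+]=O
Why: Criegee ozonolysis with reductive work-up cleaves the 1,1-disubstituted alkene much faster than ozone attacks the acylated arenes, and the dye marks the end point so that no excess oxidant builds up.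

Step 8
Reactants: 12 (2S,6S)-6-(3,5-dimethoxy-4-pivaloyloxyphenyl)-2-[2-hydroxy-2-(3-methoxy-4-pivaloyloxyphenyl)ethyl]oxan-4-one
Product: 13 (2R,6S)-6-(3,5-dimethoxy-4-pivaloyloxyphenyl)-2-[(E)-2-(3-methoxy-4-pivaloyloxyphenyl)ethenyl]oxan-4-one
Conditions: Burgess reagent (MeO2CN(−)SO2N(+)Et3), toluene, 60 °C
Reagents that add atoms: none
Why: Burgess dehydration: each carbinol epimer forms a sulfamate ester that undergoes thermal syn-elimination with one of the two C1' hydrogens, the only β-hydrogens available, under essentially neutral conditions that spare the β-alkoxy ketone from retro-oxa-Michael opening.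

Step 9
Reactants: 13 (2R,6S)-6-(3,5-dimethoxy-4-pivaloyloxyphenyl)-2-[(E)-2-(3-methoxy-4-pivaloyloxyphenyl)ethenyl]oxan-4-one
Product: 14 (2S,6S)-6-(3,5-dimethoxy-4-pivaloyloxyphenyl)-2-[2-(3-methoxy-4-pivaloyloxyphenyl)ethyl]oxan-4-one
Conditions: H2 (1 atm), 5% Pd/C, pyridine (0.5 equiv), EtOAc, 23 °C
Reagents that add atoms: none
Why: Heterogeneous catalytic hydrogenation on amine-moderated Pd/C should saturate the disubstituted styrene faster than it cleaves the allylic C2–O1 or benzylic C6–O1 bond, the dialkyl ketone and aryl esters are inert, and no stereocentre is touched.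

Step 10
Reactants: 14 (2S,6S)-6-(3,5-dimethoxy-4-pivaloyloxyphenyl)-2-[2-(3-methoxy-4-pivaloyloxyphenyl)ethyl]oxan-4-one
Product: 16 (2S,4R,6S)-2-[2-(4-hydroxy-3-methoxyphenyl)ethyl]-6-(4-hydroxy-3,5-dimethoxyphenyl)oxan-4-ol (CNP0302691.1), via oxan-4-ol dipivalate 15 (not isolated)
Conditions: LiAlH4 (3 equiv), THF, −78 °C, then → 23 °C; aq potassium sodium tartrate / NH4Cl
Reagents that add atoms: none
Why: Hydride reduction: at −78 °C the small reagent attacks the chair oxan-4-one, whose C2 and C6 substituents are equatorial, along the axial trajectory to give the equatorial (4R) alkoxide of 15, and on warming the same reagent cleaves both aryl pivalates by ester reduction and frees the phenols under a buffered work-up that avoids acid at the C6 benzylic ether.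

Compound list
1 | syringaldehyde | COc1cc(C=O)cc(OC)c1O | starting material
2 | 4-formyl-2,6-dimethoxyphenyl pivalate | COc1cc(C=O)cc(OC)c1OC(=O)C(C)(C)C | intermediate
3 | vanillin | COc1cc(C=O)ccc1O | starting material
4 | 4-formyl-2-methoxyphenyl pivalate | O=Cc1ccc(OC(=O)C(C)(C)C)c(OC)c1 | intermediate
5 | 2-(chloromethyl)allyltrimethylsilane | C=C(CCl)C[Si](C)(C)C | starting material
6 | tributyl[2-(trimethylsilylmethyl)allyl]stannane | CCCC[Sn](CCCC)(CCCC)CC(=C)C[Si](C)(C)C | intermediate
7 | 4-[(1S)-1-hydroxy-3-(trimethylsilylmethyl)but-3-en-1-yl]-2,6-dimethoxyphenyl pivalate | C[Si](C)(C)CC(=C)C[C@@H](c1cc(OC)c(OC(=O)C(C)(C)C)c(OC)c1)O | intermediate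
8 | ethyl vinyl ether | C=COCC | starting material
9 | 4-[(1S)-1-(ethenyloxy)-3-(trimethylsilylmethyl)but-3-en-1-yl]-2,6-dimethoxyphenyl pivalate | C[Si](C)(C)CC(=C)C[C@@H](c1cc(OC)c(OC(=O)C(C)(C)C)c(OC)c1)OC=C | intermediate
10 | (E)-oxocarbenium ion at C2=O1 carrying the C2' trifluoroborate aldolate (zwitterion, C6 (S), both C2' epimers) | C[Si](C)(C)CC(=C)C[C@@H](c1cc(OC)c(OC(=O)C(C)(C)C)c(OC)c1)/[O+]=C/CC(O[B-](F)(F)F)c1ccc(OC(=O)C(C)(C)C)c(OC)c1 | intermediate
11 | (2R,6S)-6-(3,5-dimethoxy-4-pivaloyloxyphenyl)-2-[2-hydroxy-2-(3-methoxy-4-pivaloyloxyphenyl)ethyl]-4-methyleneoxane, 2,6-cis, both C2' epimers | COc1cc(C(O)C[C@H]2CC(=C)C[C@@H](c3cc(OC)c(OC(=O)C(C)(C)C)c(OC)c3)O2)ccc1OC(=O)C(C)(C)C | intermediate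
12 | (2S,6S)-6-(3,5-dimethoxy-4-pivaloyloxyphenyl)-2-[2-hydroxy-2-(3-methoxy-4-pivaloyloxyphenyl)ethyl]oxan-4-one, 2,6-cis, both C2' epimers | COc1cc(C(O)C[C@H]2CC(=O)C[C@@H](c3cc(OC)c(OC(=O)C(C)(C)C)c(OC)c3)O2)ccc1OC(=O)C(C)(C)C | intermediate
13 | (2R,6S)-6-(3,5-dimethoxy-4-pivaloyloxyphenyl)-2-[(E)-2-(3-methoxy-4-pivaloyloxyphenyl)ethenyl]oxan-4-one, 2,6-cis | COc1cc(/C=C/[C@H]2CC(=O)C[C@@H](c3cc(OC)c(OC(=O)C(C)(C)C)c(OC)c3)O2)ccc1OC(=O)C(C)(C)C | intermediate
14 | (2S,6S)-6-(3,5-dimethoxy-4-pivaloyloxyphenyl)-2-[2-(3-methoxy-4-pivaloyloxyphenyl)ethyl]oxan-4-one, 2,6-cis | COc1cc(CC[C@H]2CC(=O)C[C@@H](c3cc(OC)c(OC(=O)C(C)(C)C)c(OC)c3)O2)ccc1OC(=O)C(C)(C)C | intermediate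
15 | (2S,4R,6S)-6-(3,5-dimethoxy-4-pivaloyloxyphenyl)-2-[2-(3-methoxy-4-pivaloyloxyphenyl)ethyl]oxan-4-ol, all-cis, present as its aluminium alkoxide | COc1cc(CC[C@H]2C[C@@H](O)C[C@@H](c3cc(OC)c(OC(=O)C(C)(C)C)c(OC)c3)O2)ccc1OC(=O)C(C)(C)C | intermediate
16 | (2S,4R,6S)-2-[2-(4-hydroxy-3-methoxyphenyl)ethyl]-6-(4-hydroxy-3,5-dimethoxyphenyl)oxan-4-ol (CNP0302691.1) | COc1cc(CC[C@H]2C[C@@H](O)C[C@@H](c3cc(OC)c(O)c(OC)c3)O2)ccc1O | target

Total step count: 10
Longest linear sequence: 8 steps (steps 1, 4, 5, 6, 7, 8, 9, 10)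

Steps most likely to fail

**Step 6.**
- Risk: the aldehyde may be engaged by the allylsilane terminus instead of the enol ether. The enol ether may add a second time before the ring closes. The C2' boron aldolate may ionise.
- Fallback: it sets out from 7 and 4 and returns at 14, bypassing steps 5, 8 and 9.
- Aldehyde 4 is homologated by Wittig olefination with Ph3P=CHCHO (toluene, 80 °C) to (E)-3-(3-methoxy-4-pivaloyloxyphenyl)prop-2-enal F1.
- The alkene of F1 is hydrogenated (H2, Pd/C, EtOAc) to 3-(3-methoxy-4-pivaloyloxyphenyl)propanal F2.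
- Condensation of F2 with hydroxy allylsilane 7 under Me3SiOTf in Et2O at −78 °C (intermolecular silyl-Prins pyran annulation) closes C2–C3 through the same chair. It gives (2S,6S)-6-(3,5-dimethoxy-4-pivaloyloxyphenyl)-2-[2-(3-methoxy-4-pivaloyloxyphenyl)ethyl]-4-methyleneoxane F3.
- Ozonolysis of F3 (O3, then Me2S) delivers ketone 14.

**Step 5.**
- Risk: divalent mercury may attack the allylsilane (mercuridesilylation). The exchange may stall at partial conversion. Adventitious acid may divert the alcohol into a mixed acetal.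
- Fallback: it sets out from 7 and returns at 9, building the vinyl group by carbonyl methylenation instead of vinyl transfer.
- Alcohol 7 is formylated with acetic formic anhydride and pyridine (CH2Cl2, 0 °C) to (1S)-1-(3,5-dimethoxy-4-pivaloyloxyphenyl)-3-(trimethylsilylmethyl)but-3-en-1-yl formate F4.
- One equivalent of Cp2Ti(µ-CH2)(µ-Cl)AlMe2 (Tebbe methylenation, THF–toluene, pyridine, −40 → 0 °C) converts the unhindered formate carbonyl into the vinyl ether 9. The flanked aryl pivalate should react much more slowly.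

**Step 8.**
- Risk: the benzylic sulfamate may undergo substitution instead of elimination. The β-alkoxy ketone may open by retro-oxa-Michael reaction once the conjugated styryl group is in place.
- Fallback: it sets out from 12 and returns at 14, replacing dehydration and hydrogenation by a radical deoxygenation (Barton–McCombie).
- Carbinol 12 is treated with 1,1'-thiocarbonyldiimidazole and DMAP (CH2Cl2, 23 °C). This gives O-[2-[(2S,6S)-6-(3,5-dimethoxy-4-pivaloyloxyphenyl)-4-oxooxan-2-yl]-1-(3-methoxy-4-pivaloyloxyphenyl)ethyl] imidazole-1-carbothioate F5.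
- Bu3SnH and AIBN in toluene at 80 °C reduce the stabilised benzylic radical from F5 to the C2' methylene of 14. No styrene is ever formed.

Further compounds
F1 | step 6 | (E)-3-(3-methoxy-4-pivaloyloxyphenyl)prop-2-enal | O=C/C=C/c1ccc(OC(=O)C(C)(C)C)c(OC)c1
F2 | step 6 | 3-(3-methoxy-4-pivaloyloxyphenyl)propanal | O=CCCc1ccc(OC(=O)C(C)(C)C)c(OC)c1
F3 | step 6 | (2S,6S)-6-(3,5-dimethoxy-4-pivaloyloxyphenyl)-2-[2-(3-methoxy-4-pivaloyloxyphenyl)ethyl]-4-methyleneoxane | COc1cc(CC[C@H]2CC(=C)C[C@@H](c3cc(OC)c(OC(=O)C(C)(C)C)c(OC)c3)O2)ccc1OC(=O)C(C)(C)C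
F4 | step 5 | (1S)-1-(3,5-dimethoxy-4-pivaloyloxyphenyl)-3-(trimethylsilylmethyl)but-3-en-1-yl formate | C[Si](C)(C)CC(=C)C[C@@H](c1cc(OC)c(OC(=O)C(C)(C)C)c(OC)c1)OC=O
F5 | step 8 | O-[2-[(2S,6S)-6-(3,5-dimethoxy-4-pivaloyloxyphenyl)-4-oxooxan-2-yl]-1-(3-methoxy-4-pivaloyloxyphenyl)ethyl] imidazole-1-carbothioate | COc1cc(C(OC(=S)n4ccnc4)C[C@H]2CC(=O)C[C@@H](c3cc(OC)c(OC(=O)C(C)(C)C)c(OC)c3)O2)ccc1OC(=O)C(C)(C)C
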